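**Plan**

1. Retrosynthesis: the benzyl ethers on O7 and O5' come off last. Ring C is then cut at C4–C3 and at O1–C2, giving a ring A salicylaldehyde (C4 as the formyl carbon, O1 as the hydroxyl on C8a) and a ring B aroylmethyl sulfoxonium ylide that supplies C2 and C3.
2. Enabling feature: C4 sits on C4a directly beside C8a–O1. In the salicylaldehyde the C8a oxygen can hold trivalent rhodium in a five-membered chelate that reaches only the formyl C–H, so C4 becomes an acyl–metal nucleophile towards the carbene carbon C3.
3. Ring A piece: 2,3,4-trihydroxybenzaldehyde is benzylated at O4, methylated at O2 and O3, and hydroxylated at C6, its only free ortho carbon. Ring B piece: methyl 3-hydroxy-4,5-dimethoxybenzoate is benzylated and then acylates dimethylsulfoxonium methylide.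
4. The two pieces are joined and ring C, the only ring that is built, closes in the same flask; hydrogenolysis then frees both phenols.
5. Stereochemistry: the target has no stereocentre, so nothing has to be controlled.

Key step: step 6

Assumption: in step 3 the new phenolic oxygen is counted as coming from water (the hydrate water of p-TsOH·H2O), whichever oxygen nucleophile first bonds to C6 on palladium.

**Route**

Step 1
Reactants: 1 2,3,4-trihydroxybenzaldehyde; 2 benzyl bromide
Product: 3 4-(benzyloxy)-2,3-dihydroxybenzaldehyde
Conditions: BnBr (1.0 equiv), NaHCO3 (1.2 equiv), DMF, 40 °C, N2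
Reagents that add atoms: benzyl bromide, BrCc1ccccc1
Why: Williamson etherification under a weak base should go to O4 alone, because the 4-OH para to the formyl group is the most acidic phenol, the 2-OH is tied up in a hydrogen bond to C=O and the 3-OH is not conjugated with the carbonyl.

Step 2
Reactants: 3 4-(benzyloxy)-2,3-dihydroxybenzaldehyde; 4 iodomethane
Product: 5 4-(benzyloxy)-2,3-dimethoxybenzaldehyde
Conditions: MeI (3 equiv), K2CO3 (3 equiv), DMF, 50 °C, N2
Reagents that add atoms: iodomethane, CI
Why: Twofold Williamson O-methylation with carbonate in DMF is forcing enough to alkylate the chelated 2-OH as well, and the non-enolisable aldehyde and the benzyl ether are inert to it.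

Step 3
Reactants: 5 4-(benzyloxy)-2,3-dimethoxybenzaldehyde
Product: 6 4-(benzyloxy)-6-hydroxy-2,3-dimethoxybenzaldehyde
Conditions: Pd(OAc)2 (10 mol%), 4-chloroanthranilic acid (50 mol%), 1-fluoro-2,4,6-trimethylpyridinium triflate (1.5 equiv), p-TsOH·H2O (2 equiv), AcOH, 90 °C; aqueous work-up
Reagents that add atoms: water, O
Why: This is a palladium-catalysed transient-directing-group ortho C–H hydroxylation of a benzaldehyde: the catalytic imine-carboxylate chelate places divalent palladium at C6, the only ortho C–H because C2 carries a methoxy group, the N-fluoropyridinium salt oxidises the palladacycle to tetravalent palladium, and C–O reductive elimination followed by imine hydrolysis should leave the salicylaldehyde.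

Step 4
Reactants: 7 methyl 3-hydroxy-4,5-dimethoxybenzoate; 2 benzyl bromide
Product: 8 methyl 3-(benzyloxy)-4,5-dimethoxybenzoate
Conditions: BnBr (1.2 equiv), K2CO3 (2 equiv), DMF, 60 °C
Reagents that add atoms: benzyl bromide, BrCc1ccccc1
Why: Williamson etherification of the single phenol is unambiguous, and the methyl ester does not react with carbonate in dry DMF.

Step 5
Reactants: 8 methyl 3-(benzyloxy)-4,5-dimethoxybenzoate; 9 trimethylsulfoxonium iodide
Product: 11 1-[3-(benzyloxy)-4,5-dimethoxyphenyl]-2-[dimethyl(oxo)-λ6-sulfanylidene]ethan-1-one, via dimethylsulfoxonium methylide 10 (not isolated)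
Conditions: Me3S(O)I (3 equiv), KOtBu (3 equiv), THF, reflux; then 8, reflux
Reagents that add atoms: trimethylsulfoxonium iodide, C[S+](C)(C)=O.[I-]
Why: Acyl substitution of the methyl ester by the Corey–Chaykovsky methylide gives a β-keto sulfoxonium salt that is deprotonated at once to the stabilised ylide, which does not react further and leaves the ethers untouched.

Step 6
Reactants: 6 4-(benzyloxy)-6-hydroxy-2,3-dimethoxybenzaldehyde; 11 1-[3-(benzyloxy)-4,5-dimethoxyphenyl]-2-[dimethyl(oxo)-λ6-sulfanylidene]ethan-1-one
Product: 14 7-(benzyloxy)-2-[3-(benzyloxy)-4,5-dimethoxyphenyl]-5,6-dimethoxy-4H-chromen-4-one, via diketone 12 (not isolated), via hemiketal 13 (not isolated)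
Conditions: [Cp*RhCl2]2 (4 mol%), AgSbF6 (16 mol%), NaOAc (0.5 equiv), AcOH (1 equiv), ClCH2CH2Cl, 100 °C, N2
Reagents that add atoms: none
Why: The phenoxide of 6 binds the Cp*-ligated trivalent rhodium cation and acetate-assisted cleavage of the formyl C–H gives a five-membered acyl rhodacycle; ylide 11 then coordinates through carbon, loses dimethyl sulfoxide to a rhodium carbene, and migratory insertion of the acyl group forms C4–C3. Protonolysis by acetic acid releases diketone 12 and returns the catalyst, after which the C8a hydroxyl adds to the ring B carbonyl (6-exo-trig, forming O1–C2) to give hemiketal 13, which loses water to the pyranone of ring C. The closest known reaction type is the annulation of salicylaldehydes with α-aroyl sulfoxonium ylides to flavones under trivalent rhodium catalysis, from which this case differs only in its ether substituents. No stereocentre is created, since C2 of 13 is transient and becomes trigonal on dehydration. The step needs formyl C–H activation to win over aryl C–H activation and over carbene O–H insertion; the O(C8a)–Rh chelate secures this because it reaches the formyl hydrogen through a five-membered ring, whereas the ring C–H next to the hydroxyl would need a four-membered one and the other ortho position carries a methoxy group.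

Step 7
Reactants: 14 7-(benzyloxy)-2-[3-(benzyloxy)-4,5-dimethoxyphenyl]-5,6-dimethoxy-4H-chromen-4-one
Product: 15 7,5'-dihydroxy-5,6,3',4'-tetramethoxyflavone
Conditions: H2 (1 atm), 10% Pd/C, THF/MeOH, rt
Reagents that add atoms: none
Why: Catalytic hydrogenolysis cleaves both aryl benzyl ethers under conditions that normally spare the vinylogous ester C2=C3 of a flavone and the four methyl ethers.

**Compound list**

1 | 2,3,4-trihydroxybenzaldehyde | O=Cc1ccc(O)c(O)c1O | starting material
2 | benzyl bromide | BrCc1ccccc1 | starting material
3 | 4-(benzyloxy)-2,3-dihydroxybenzaldehyde | O=Cc1ccc(OCc2ccccc2)c(O)c1O | intermediate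
4 | iodomethane | CI | starting material
5 | 4-(benzyloxy)-2,3-dimethoxybenzaldehyde | COc1c(C=O)ccc(OCc2ccccc2)c1OC | intermediate
6 | 4-(benzyloxy)-6-hydroxy-2,3-dimethoxybenzaldehyde | COc1c(OC)c(OCc2ccccc2)cc(O)c1C=O | intermediate
7 | methyl 3-hydroxy-4,5-dimethoxybenzoate | COC(=O)c1cc(O)c(OC)c(OC)c1 | starting material
8 | methyl 3-(benzyloxy)-4,5-dimethoxybenzoate | COC(=O)c1cc(OC)c(OC)c(OCc2ccccc2)c1 | intermediate
9 | trimethylsulfoxonium iodide | C[S+](C)(C)=O.[I-] | starting material
10 | dimethylsulfoxonium methylide (formed in the flask, not isolated) | C=S(C)(C)=O | intermediate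
11 | 1-[3-(benzyloxy)-4,5-dimethoxyphenyl]-2-[dimethyl(oxo)-λ6-sulfanylidene]ethan-1-one | COc1cc(C(=O)C=S(C)(C)=O)cc(OCc2ccccc2)c1OC | intermediate
12 | 1-[4-(benzyloxy)-6-hydroxy-2,3-dimethoxyphenyl]-3-[3-(benzyloxy)-4,5-dimethoxyphenyl]propane-1,3-dione (diketone, not isolated) | COc1cc(C(=O)CC(=O)c2c(O)cc(OCc3ccccc3)c(OC)c2OC)cc(OCc2ccccc2)c1OC | intermediate
13 | 7-(benzyloxy)-2-[3-(benzyloxy)-4,5-dimethoxyphenyl]-2-hydroxy-5,6-dimethoxy-2,3-dihydro-4H-chromen-4-one (hemiketal, racemic at C2, not isolated) | COc1cc(C2(O)CC(=O)c3c(OC)c(OC)c(OCc4ccccc4)cc3O2)cc(OCc2ccccc2)c1OC | intermediate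
14 | 7-(benzyloxy)-2-[3-(benzyloxy)-4,5-dimethoxyphenyl]-5,6-dimethoxy-4H-chromen-4-one | COc1cc(-c2cc(=O)c3c(OC)c(OC)c(OCc4ccccc4)cc3o2)cc(OCc2ccccc2)c1OC | intermediate
15 | 7,5'-dihydroxy-5,6,3',4'-tetramethoxyflavone | COc1cc(-c2cc(=O)c3c(OC)c(OC)c(O)cc3o2)cc(O)c1OC | target

**Count**

Total: 7 steps. Longest linear sequence: 5 steps (steps 1, 2, 3, 6, 7 from compound 1); the ring B branch (steps 4, 5) joins at step 6.

**Steps most likely to fail, with fallbacks**

Step 3. The hot sulfonic acid and N-fluoropyridinium medium may cleave the 4-O-benzyl ether by acidolysis, may over-oxidise the very electron-rich phenol as it forms, or palladation may stall because imine condensation next to the 2-methoxy group is slow. The fallback replaces electrophilic palladation by anionic chemistry and sets out from aldehyde 5. The formyl group is masked in the flask as its α-amino alkoxide with lithium N,N,N'-trimethylethylenediamide (THF, −20 °C). The chelating side arm then directs n-BuLi to C6, and B(OMe)3 traps the aryllithium. Aqueous work-up returns the aldehyde as [5-(benzyloxy)-2-formyl-3,4-dimethoxyphenyl]boronic acid F1. Ipso-oxidation of the C–B bond with N-methylmorpholine N-oxide (CH2Cl2, rt), which tolerates aldehydes, gives salicylaldehyde 6, where the route is rejoined.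

Step 6. Formyl C–H cleavage beside the 2-methoxy group may be slow, so that decarbonylation of the acyl rhodium, carbene O–H insertion into the phenol, or ketone-directed self-condensation of the ylide take over. The fallback builds the same diketone by enolate chemistry and sets out from salicylaldehyde 6. MeMgBr (3 equiv, THF, 0 °C) adds to the formyl group to give racemic 1-[4-(benzyloxy)-6-hydroxy-2,3-dimethoxyphenyl]ethan-1-ol F2. MnO2 (CH2Cl2, rt) oxidises the benzylic alcohol to 1-[4-(benzyloxy)-6-hydroxy-2,3-dimethoxyphenyl]ethan-1-one F3. Its dianion, made with LiN(SiMe3)2 (THF, −78 °C to rt), undergoes a crossed Claisen condensation with ester 8 and rejoins the route at diketone 12. Diketone 12 is then cyclodehydrated with catalytic p-TsOH in toluene at reflux to flavone 14.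

Step 1. Ionisation may not stay at O4, leading to a second alkylation at O3, and the pyrogallol-type anion may be oxidised by air. The fallback masks the neighbouring oxygens and sets out from compound 1. In aqueous borax and NaOH, O2 and O3 are tied up as the cyclic borate sodium 4-formyl-2,2,7-trihydroxy-1,3,2-benzodioxaborol-2-uide F4. BnBr then alkylates the only free oxygen, O4, to give sodium 7-(benzyloxy)-4-formyl-2,2-dihydroxy-1,3,2-benzodioxaborol-2-uide F5. Acidification hydrolyses the borate and returns to the route at compound 3.

**Further compounds**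

F1 | step 3 | [5-(benzyloxy)-2-formyl-3,4-dimethoxyphenyl]boronic acid | COc1c(OC)c(OCc2ccccc2)cc(B(O)O)c1C=O
F2 | step 6 | 1-[4-(benzyloxy)-6-hydroxy-2,3-dimethoxyphenyl]ethan-1-ol (racemic) | COc1c(OC)c(OCc2ccccc2)cc(O)c1C(C)O
F3 | step 6 | 1-[4-(benzyloxy)-6-hydroxy-2,3-dimethoxyphenyl]ethan-1-one | COc1c(OC)c(OCc2ccccc2)cc(O)c1C(C)=O
F4 | step 1 | sodium 4-formyl-2,2,7-trihydroxy-1,3,2-benzodioxaborol-2-uide | [Na+].O=Cc1ccc(O)c2O[B-](O)(O)Oc12
F5 | step 1 | sodium 7-(benzyloxy)-4-formyl-2,2-dihydroxy-1,3,2-benzodioxaborol-2-uide | [Na+].O=Cc1ccc(OCc3ccccc3)c2O[B-](O)(O)Oc12
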